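Monomer in chains is the one species read in these runs, and the flask is asked for its highest value.

| flask | solid monomer | initiator | remark | time |
|---|---|---|---|---|
| gamma | 0.14 M | 1 mM | run made earlier |  |
| delta | 0.22 M | 1 mM | run made earlier |  |
| eta | 0.10 M | 1.5 mM | run made earlier |  |
| flask | 0.10 M | 1.0 mM |  | 25 min |

| run | time / min | monomer in chains / % |
|---|---|---|
| gamma | 0.333 | 8.0 |
| gamma | 0.500 | 22.3 |
| gamma | 1.00 | 71.7 |
| gamma | 2.00 | 80.0 |
| gamma | 4.00 | 68.5 |
| gamma | 8.00 | 62.9 |
| gamma | 15.0 | 62.5 |
| delta | 0.333 | 5.7 |
| delta | 0.500 | 13.3 |
| delta | 1.00 | 45.6 |
| delta | 2.00 | 85.7 |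
| delta | 4.00 | 74.0 |
| delta | 8.00 | 65.1 |
| delta | 15.0 | 62.4 |
| eta | 0.333 | 15.2 |
| eta | 0.833 | 78.6 |
| eta | 2.00 | 67.5 |
| eta | 6.00 | 62.6 |
| eta | 15.0 | 62.1 |

(standard deviation of a reading: 0.3 percentage points)

- the moment within 25 min at which there is most monomer in chains
- the amount of monomer in chains, in percent of the solid monomer charged, at that time

Take the rise first. At 1.00 min gamma and delta read the same [monomer in chains], 0.100 M and 0.100 M, although delta was charged with more solid, so at this initiator charge the early rise of these two runs lies close to one curve in molar amount. Next comes the fall. Each run passes a high reading and sinks, and the last readings of gamma, delta and eta average 62.3%. This end share, the part of the charged monomer that stays in chains once the readings stop moving, shows no trend with charge across these runs. Such a level reads like thermodynamic control, and the peak like a kinetic excess over it. Last comes the initiator. Eta, with the flask's solid charge but more initiator, reads 78.6% at 0.833 min.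

At 1.00 min gamma and delta read about as much monomer in chains as the flask's solid charge of 0.10 M. The reckoning here therefore expects the flask's peak near that time, later than eta's reading and above the end share, and then a fall towards that share. The forecast gives 0.95 min and 80%, on the grounds that “growth is limited by dissolution and initiation”.

The flask peaks at 84.1% at 1.16 min, with 2.81% of its charge still free monomer at that moment.

    free monomer + initiator → living end + monomer in chains (k = 0.640 M⁻¹ s⁻¹)
    free monomer + living end → monomer in chains + living end, rate k2*[living end]*[free monomer] (k = 150 M⁻¹ s⁻¹)
    monomer in chains + initiator ⇌ isomer of the product + initiator, rate k3*[initiator]*[monomer in chains] forward; the back reaction follows from the equilibrium constant (K = 0.600, k = 13.0 M⁻¹ s⁻¹)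
    solid monomer ⇌ free monomer, rate k4*(cs4 - [free monomer]) while solid is left; crystals form when [free monomer] > cs4 (solubility = 0.0690 M, k = 0.0590 s⁻¹)

That peak stands 22 percentage points above the end share. At 25.0 min the flask holds 62.5% in chains and 37.5% isomer of the product. A neighbour flask with 0.040 M of solid monomer peaks at 77.9%, 16 points above the end share, and holds 62.5% at 25.0 min.

The earlier runs and the new flask come from a simulation with constants of no real substance.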